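A closed, stirred vessel holds suspended solid substrate, which dissolves to starting material. Starting material binds partner to give intermediate, and intermediate gives target and released group. Two side routes stand beside this: starting material with intermediate gives side product, and protic impurity quenches partner.

in all of them: solid substrate 0.053 M; partner 0.0795 M; protic impurity 1.06 mM

| flask | remark | time |
|---|---|---|
| eta | the very flask that is asked about, followed so far |  |
| flask |  | 8.0 d |

eta run (percent of the solid substrate charged)

| time / d | target / % |
|---|---|
| 1.25 | 64.7 |
| 2.50 | 67.3 |
| 4.00 | 67.8 |
| 5.00 | 67.3 |
| 6.00 | 67.3 |
| 8.00 | 66.7 |

(readings scatter by 0.3 percentage points)

- percentages count the solid substrate that a species holds: one side product counts as two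
- solid, in amounts per volume of the solution: solid substrate
- target that was removed still counts
- reactions considered so far: starting material + partner <-> intermediate; intermediate <-> target + released group; solid substrate <-> starting material; starting material + intermediate -> side product; partner + protic impurity -> quenched reagent
- at the start none of the solid substrate is in solution
- additions bring no volume worth counting

- midnight: at 8.0 d add partner, 100% of the amount charged, then wait 8.0 d
- autumn: at 8.0 d take out 90% of the target then present, then wait 8.0 d
- summer: change nothing and wait 8.0 d more

- target, in percent of the solid substrate first charged, at 8.0 d
- the option that brings most further target ("none" if no option brings more than 2 percentage points) (midnight / autumn / summer / none)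
- target present, with what was taken out counted in, in percent of the solid substrate first charged, after midnight
- target present, with what was taken out counted in, in percent of the solid substrate first charged, after summer

In this flask the target readings stay nearly flat from 2.50 d, so the two reversible steps can be taken as at equilibrium. The intermediate then cancels, leaving the overall equilibrium constant, Q = c(target)·c(released group)/(c(starting material)·c(partner)). The last reading gives c(target) = 0.0354 M, and c(released group) is the same.

The shortfall can hold at most 0.0176 M of free starting material, and free partner is at most 0.0431 M. My reckoning therefore gives the floor of the quotient, 1.64. Any shortfall sitting in side product raises Q above this floor and is lost to midnight.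

The readings of this flask fall by 1.1 percentage points from 4.00 d to 8.00 d, which is 3.67 times the scatter of one reading. I read this as side product still forming, so I hold any gain from midnight as a ceiling, not an expectation.

The neighbouring flask has the same charges except 0.021 M of solid substrate. It carries 3.79 equiv of partner against 1.50 equiv here, so at the same Q it should end with a higher share as target.

The forecast gives 67% now, midnight as the best option, 81% after midnight and 66.4% after summer: "I therefore read the plateau as the reversible equilibrium, not reagent exhaustion". I part from it on midnight, whose gain I hold as a ceiling.

The flask stands at 66.8%, and the best option is none: midnight changes the target by −0.32 points, to 66.5%, and summer ends at 65.1%. In this flask at 8.00 d the side product holds 30.8% and the starting material 0.461%.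

    starting material + partner ⇌ intermediate (K = 120 M⁻¹, k = 0.180 M⁻¹ min⁻¹)
    intermediate ⇌ target + released group (K = 1.20 M, k = 0.00350 min⁻¹)
    solid substrate ⇌ starting material, rate k3*(cs3 - [starting material]) while solid is left; crystals form when [starting material] > cs3 (solubility = 23.0 mM, k = 0.00220 min⁻¹)
    starting material + intermediate → side product (k = 0.180 M⁻¹ min⁻¹)
    partner + protic impurity → quenched reagent (k = 2.40 M⁻¹ min⁻¹)

The amounts in this flask at that time give Q = 152, which is 92.3 times the floor. The neighbouring flask, with target 80.2% and starting material 0.157%, gives Q = 145.

The runs were computed for an exercise, and the scatter is random.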